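The ring enol acetate (C3–OAc on the C3=C4 double bond, beside the C2 ketone) is read as a masked cyclohexane-1,2-dione, so the ring bond between the methyl-bearing C4 and the carbinol carbon C5 is an aldol bond. The key step closes an acyclic 1,2-diketone aldehyde by a proline-catalysed intramolecular aldol addition: C4 is the only enolisable dione position because C1 already carries the exocyclic tetrasubstituted alkene. One operation forms the six-membered ring, sets C5 and, by tautomerisation, gives the diosphenol, so all C4 and enamine isomers converge. The precursor, with side-chain angelate in place, comes from an alkoxide-directed anti-carbomagnesiation of a chiral propargylic alcohol.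

Key step: step 13

Remark: ring atoms are labelled C1 (alkylidene-bearing carbon), C2 (ketone), C3 (acetoxy carbon), C4 (methyl-bearing carbon), C5 (carbinol) and C6 (CH2); the two oxygenated carbons that become C2 and C3 are carried as diastereomer mixtures (left open in the SMILES) because step 12 oxidises both.

Step 1
Reactants: 1 ethyl 2-hydroxybutanoate (racemic)
Product: 2 ethyl 2-[(tert-butyldimethylsilyl)oxy]butanoate
Conditions: TBSCl, imidazole, DMF, rt
Reagents that add atoms: tert-butyldimethylsilyl chloride, CC(C)(C)[Si](C)(C)Cl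
Why: Standard imidazole-promoted silylation of a secondary alcohol; the stereocentre is carried racemic because it is oxidised to a ketone in step 12.

Step 2
Reactants: 2 ethyl 2-[(tert-butyldimethylsilyl)oxy]butanoate
Product: 4 4-[(tert-butyldimethylsilyl)oxy]hex-1-yn-3-ol (diastereomer mixture), via silyloxy aldehyde 3 (not isolated)
Conditions: DIBAL-H, CH2Cl2, −78 °C; then HC≡CMgBr, THF, −78 → 0 °C; Rochelle salt
Reagents that add atoms: ethynylmagnesium bromide, C#C[Mg]Br
Why: One-pot DIBAL-H half-reduction and Grignard addition, in which the aluminium hemiacetal of the α-silyloxy ester releases aldehyde 3 only as the acetylide adds, so the labile aldehyde is never isolated; the new carbinol centre is left uncontrolled because it also becomes a ketone in step 12.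

Step 3
Reactants: 4 4-[(tert-butyldimethylsilyl)oxy]hex-1-yn-3-ol
Product: 5 3,4-bis[(tert-butyldimethylsilyl)oxy]hex-1-yne
Conditions: TBSOTf, 2,6-lutidine, CH2Cl2, 0 °C
Reagents that add atoms: tert-butyldimethylsilyl triflate, CC(C)(C)[Si](C)(C)OS(=O)(=O)C(F)(F)F
Why: Silyl triflate silylation of the hindered propargylic alcohol masks this oxygen, so that the hydroxyl made in step 6 is the only directing group in step 7.

Step 4
Reactants: 6 4-methylpent-3-enoic acid
Product: 8 N-methoxy-N,4-dimethylpent-3-enamide, via acyl imidazole 7 (not isolated)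
Conditions: CDI, CH2Cl2, rt; then MeNH(OMe)·HCl, rt
Reagents that add atoms: N,O-dimethylhydroxylamine hydrochloride, CNOC.Cl; 1,1'-carbonyldiimidazole (imidazolyl group of intermediate 7 only), O=C(n1ccnc1)n1ccnc1
Why: Carbonyldiimidazole activation and aminolysis give the Weinreb amide under neutral conditions that leave the β,γ-double bond out of conjugation.

Step 5
Reactants: 5 3,4-bis[(tert-butyldimethylsilyl)oxy]hex-1-yne; 8 N-methoxy-N,4-dimethylpent-3-enamide
Product: 10 8,9-bis[(tert-butyldimethylsilyl)oxy]-2-methylundec-2-en-6-yn-5-one, via lithium acetylide 9 (not isolated)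
Conditions: n-BuLi, THF, −78 °C; then 8, −78 → 0 °C; aq. NH4Cl
Reagents that add atoms: n-butyllithium (lithium of intermediate 9 only), [Li]CCCC
Why: Weinreb ketone synthesis, in which the lithium acetylide adds only once because the chelated tetrahedral adduct survives until the quench.

Step 6
Reactants: 10 8,9-bis[(tert-butyldimethylsilyl)oxy]-2-methylundec-2-en-6-yn-5-one
Product: 11 (5S)-8,9-bis[(tert-butyldimethylsilyl)oxy]-2-methylundec-2-en-6-yn-5-ol
Conditions: Ru[(S,S)-TsDPEN](p-cymene) (2 mol%), i-PrOH, rt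
Reagents that add atoms: none
Why: Noyori asymmetric transfer hydrogenation of an alkynyl ketone, in which the (S,S)-catalyst distinguishes the alkynyl from the sp3 substituent and should deliver hydride to the face that gives the (S)-propargylic alcohol, while the base-free medium does not isomerise the skipped enone.

Step 7
Reactants: 11 (5S)-8,9-bis[(tert-butyldimethylsilyl)oxy]-2-methylundec-2-en-6-yn-5-ol
Product: 13 (5S,6Z)-8,9-bis[(tert-butyldimethylsilyl)oxy]-7-iodo-2,6-dimethylundeca-2,6-dien-5-ol, via alkenylmagnesium chelate 12 (not isolated)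
Conditions: MeMgBr (4 equiv), CuI (20 mol%), THF, −20 °C → rt; then I2, THF, −78 → 0 °C
Reagents that add atoms: methylmagnesium bromide, C[Mg]Br; iodine, II
Why: Alkoxide-directed anti-carbomagnesiation of a propargylic alcohol, in which the magnesium alkoxide delivers methyl to the proximal alkyne carbon and magnesium to the distal one within the five-membered chelate 12; iodinolysis with retention should give the tetrasubstituted alkene with the carbinol carbon cis to iodine, which fixes the later exocyclic alkene geometry.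

Step 8
Reactants: 13 (5S,6Z)-8,9-bis[(tert-butyldimethylsilyl)oxy]-7-iodo-2,6-dimethylundeca-2,6-dien-5-ol
Product: 14 (5S,6E)-8,9-bis[(tert-butyldimethylsilyl)oxy]-7-ethenyl-2,6-dimethylundeca-2,6-dien-5-ol
Conditions: CH2=CHSnBu3, Pd2(dba)3 (5 mol%), AsPh3 (20 mol%), CuI (10 mol%), NMP, 40 °C
Reagents that add atoms: tributyl(vinyl)stannane, C=C[Sn](CCCC)(CCCC)CCCC
Why: Stille coupling replaces iodine by vinyl with retention of alkene geometry under neutral conditions that tolerate the free alcohol and the silyl ethers.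

Step 9
Reactants: 14 (5S,6E)-8,9-bis[(tert-butyldimethylsilyl)oxy]-7-ethenyl-2,6-dimethylundeca-2,6-dien-5-ol; 15 angelic acid [(Z)-2-methylbut-2-enoic acid]
Product: 17 (5S,6E)-8,9-bis[(tert-butyldimethylsilyl)oxy]-7-ethenyl-2,6-dimethylundeca-2,6-dien-5-yl (Z)-2-methylbut-2-enoate, via mixed anhydride 16 (not isolated)
Conditions: 15, 2,4,6-Cl3C6H2COCl, Et3N, toluene, rt; then 14, toluene, 70 °C
Reagents that add atoms: 2,4,6-trichlorobenzoyl chloride (aroyl group of intermediate 16 only), O=C(Cl)c1c(Cl)cc(Cl)cc1Cl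
Why: Yamaguchi mixed-anhydride esterification of the only free hydroxyl, run without DMAP or strong base so that the Z geometry of the angelate is kept.

Step 10
Reactants: 17 (5S,6E)-8,9-bis[(tert-butyldimethylsilyl)oxy]-7-ethenyl-2,6-dimethylundeca-2,6-dien-5-yl (Z)-2-methylbut-2-enoate
Product: 19 (5S,6E)-8,9-bis[(tert-butyldimethylsilyl)oxy]-7-(2-hydroxyethyl)-2,6-dimethylundeca-2,6-dien-5-yl (Z)-2-methylbut-2-enoate, via alkylborane 18 (not isolated)
Conditions: 9-BBN, THF, 0 °C → rt; then aq. NaOAc, 30% H2O2, 0 °C → rt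
Reagents that add atoms: 9-borabicyclo[3.3.1]nonane (boryl group of intermediate 18 only), B1C2CCCC1CCC2; hydrogen peroxide, OO
Why: Hydroboration–oxidation with 9-BBN is anti-Markovnikov and selective for the monosubstituted alkene over the tri- and tetrasubstituted alkenes and the enoate, and the buffered peroxide spares the ester.

Step 11
Reactants: 19 (5S,6E)-8,9-bis[(tert-butyldimethylsilyl)oxy]-7-(2-hydroxyethyl)-2,6-dimethylundeca-2,6-dien-5-yl (Z)-2-methylbut-2-enoate
Product: 20 (5S,6E)-8,9-dihydroxy-7-(2-hydroxyethyl)-2,6-dimethylundeca-2,6-dien-5-yl (Z)-2-methylbut-2-enoate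
Conditions: HF·pyridine, pyridine, THF, 0 °C → rt
Reagents that add atoms: none
Why: Fluoride desilylation with buffered HF·pyridine removes both silyl ethers without touching the allylic ester.

Step 12
Reactants: 20 (5S,6E)-8,9-dihydroxy-7-(2-hydroxyethyl)-2,6-dimethylundeca-2,6-dien-5-yl (Z)-2-methylbut-2-enoate
Product: 21 (5S,6E)-2,6-dimethyl-8,9-dioxo-7-(2-oxoethyl)undeca-2,6-dien-5-yl (Z)-2-methylbut-2-enoate
Conditions: (COCl)2, DMSO, CH2Cl2, −78 °C; then i-Pr2NEt, −78 → −40 °C; cold pH 7 buffer; used at once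
Reagents that add atoms: none
Why: Swern oxidation activates all three hydroxyls as alkoxysulfonium salts before base is added, so the vicinal diol becomes the 1,2-dione without C–C cleavage and no lactol can form and be over-oxidised; every diastereomer of 20 converges on the single compound 21.

Step 13
Reactants: 21 (5S,6E)-2,6-dimethyl-8,9-dioxo-7-(2-oxoethyl)undeca-2,6-dien-5-yl (Z)-2-methylbut-2-enoate
Product: 23 (2E,3S)-2-[(5R)-3,5-dihydroxy-4-methyl-2-oxocyclohex-3-en-1-ylidene]-6-methylhept-5-en-3-yl (Z)-2-methylbut-2-enoate, via ketol 22 (not isolated)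
Conditions: (S)-proline (30 mol%), DMSO, rt
Reagents that add atoms: none
Why: (S)-Proline condenses with the C3 carbonyl of the dione (C2 has no hydrogen on its C1 side and cannot form an enamine), the C3=C4 enamine adds to the C5 aldehyde, and hydrolysis gives ketol 22, which enolises towards C4 to the conjugated diosphenol 23. The closest known reaction type is the amino-acid-catalysed intramolecular aldol addition of keto carbonyl compounds (Hajos–Parrish ketol formation). The six-membered ring closes in the 6-(enolendo)-exo-trig mode. C5 is set by the catalyst: in the carboxylic-acid-bridged anti-enamine transition state the C6–C1–C2 tether must lie over the C2 side of the enamine, so the hydrogen-bonded aldehyde should be attacked on its Si face, which is (5R); the side-chain stereocentre is six bonds away, and the transient C4 centre and the enamine geometry are erased on tautomerisation. The step needs chemoselectivity for C4 enolisation over deconjugation of the β,γ-unsaturated aldehyde and over dehydration; this is secured because only the C4 enamine can reach a six-membered ring (reaction through C6 would close a three- or four-membered ring) and because tautomerisation to 23 takes the product out of the retro-aldol and E1cB manifolds.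

Step 14
Reactants: 23 (2E,3S)-2-[(5R)-3,5-dihydroxy-4-methyl-2-oxocyclohex-3-en-1-ylidene]-6-methylhept-5-en-3-yl (Z)-2-methylbut-2-enoate
Product: 24 (2E,3S)-2-[(5R)-3-acetoxy-5-hydroxy-4-methyl-2-oxocyclohex-3-en-1-ylidene]-6-methylhept-5-en-3-yl (Z)-2-methylbut-2-enoate
Conditions: Ac2O (1.05 equiv), Et3N (1.1 equiv), CH2Cl2, −40 °C
Reagents that add atoms: acetic anhydride, CC(=O)OC(C)=O
Why: Acetylation of the diosphenol as its ammonium enolate (enol pKa about 10) should be much faster than that of the neutral secondary C5 hydroxyl at low temperature without DMAP, giving the enol acetate selectively.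

Compound list
1 | ethyl 2-hydroxybutanoate (racemic) | CCC(O)C(=O)OCC | starting material
2 | ethyl 2-[(tert-butyldimethylsilyl)oxy]butanoate (racemic) | CCC(O[Si](C)(C)C(C)(C)C)C(=O)OCC | intermediate
3 | 2-[(tert-butyldimethylsilyl)oxy]butanal (racemic, held as its aluminium hemiacetal; not isolated) | CCC(O[Si](C)(C)C(C)(C)C)C=O | intermediate
4 | 4-[(tert-butyldimethylsilyl)oxy]hex-1-yn-3-ol (diastereomer mixture) | CCC(O[Si](C)(C)C(C)(C)C)C(O)C#C | intermediate
5 | 3,4-bis[(tert-butyldimethylsilyl)oxy]hex-1-yne (diastereomer mixture) | CCC(O[Si](C)(C)C(C)(C)C)C(O[Si](C)(C)C(C)(C)C)C#C | intermediate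
6 | 4-methylpent-3-enoic acid | CC(C)=CCC(=O)O | starting material
7 | 1-(4-methylpent-3-enoyl)imidazole (not isolated) | CC(C)=CCC(=O)n1ccnc1 | intermediate
8 | N-methoxy-N,4-dimethylpent-3-enamide | CC(C)=CCC(=O)N(C)OC | intermediate
9 | lithium acetylide of 5, 3,4-bis[(tert-butyldimethylsilyl)oxy]hex-1-yn-1-yllithium (not isolated) | [Li]C#CC(O[Si](C)(C)C(C)(C)C)C(O[Si](C)(C)C(C)(C)C)CC | intermediate
10 | 8,9-bis[(tert-butyldimethylsilyl)oxy]-2-methylundec-2-en-6-yn-5-one | CC(C)=CCC(=O)C#CC(O[Si](C)(C)C(C)(C)C)C(O[Si](C)(C)C(C)(C)C)CC | intermediate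
11 | (5S)-8,9-bis[(tert-butyldimethylsilyl)oxy]-2-methylundec-2-en-6-yn-5-ol | CC(C)=CC[C@H](O)C#CC(O[Si](C)(C)C(C)(C)C)C(O[Si](C)(C)C(C)(C)C)CC | intermediate
12 | cyclic alkenylmagnesium alkoxide, (5S)-3-[1,2-bis(silyloxy)butyl]-4-methyl-5-(3-methylbut-2-enyl)-2,5-dihydro-1,2-oxamagnesole (not isolated) | CC(C)=CC[C@@H]1O[Mg]C(C(O[Si](C)(C)C(C)(C)C)C(O[Si](C)(C)C(C)(C)C)CC)=C1C | intermediate
13 | (5S,6Z)-8,9-bis[(tert-butyldimethylsilyl)oxy]-7-iodo-2,6-dimethylundeca-2,6-dien-5-ol | CC(C)=CC[C@H](O)/C(C)=C(\I)C(O[Si](C)(C)C(C)(C)C)C(O[Si](C)(C)C(C)(C)C)CC | intermediate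
14 | (5S,6E)-8,9-bis[(tert-butyldimethylsilyl)oxy]-7-ethenyl-2,6-dimethylundeca-2,6-dien-5-ol | CC(C)=CC[C@H](O)/C(C)=C(\C=C)C(O[Si](C)(C)C(C)(C)C)C(O[Si](C)(C)C(C)(C)C)CC | intermediate
15 | angelic acid, (Z)-2-methylbut-2-enoic acid | C/C=C(/C)C(=O)O | starting material
16 | (Z)-2-methylbut-2-enoic 2,4,6-trichlorobenzoic anhydride (not isolated) | C/C=C(/C)C(=O)OC(=O)c1c(Cl)cc(Cl)cc1Cl | intermediate
17 | (5S,6E)-8,9-bis[(tert-butyldimethylsilyl)oxy]-7-ethenyl-2,6-dimethylundeca-2,6-dien-5-yl (Z)-2-methylbut-2-enoate | CC(C)=CC[C@H](OC(=O)/C(C)=C\C)/C(C)=C(\C=C)C(O[Si](C)(C)C(C)(C)C)C(O[Si](C)(C)C(C)(C)C)CC | intermediate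
18 | B-alkyl-9-BBN adduct of 17, boron on the terminal carbon of the former vinyl group (not isolated) | CC(C)=CC[C@H](OC(=O)/C(C)=C\C)/C(C)=C(\CCB1C2CCCC1CCC2)C(O[Si](C)(C)C(C)(C)C)C(O[Si](C)(C)C(C)(C)C)CC | intermediate
19 | (5S,6E)-8,9-bis[(tert-butyldimethylsilyl)oxy]-7-(2-hydroxyethyl)-2,6-dimethylundeca-2,6-dien-5-yl (Z)-2-methylbut-2-enoate | CC(C)=CC[C@H](OC(=O)/C(C)=C\C)/C(C)=C(\CCO)C(O[Si](C)(C)C(C)(C)C)C(O[Si](C)(C)C(C)(C)C)CC | intermediate
20 | (5S,6E)-8,9-dihydroxy-7-(2-hydroxyethyl)-2,6-dimethylundeca-2,6-dien-5-yl (Z)-2-methylbut-2-enoate | CC(C)=CC[C@H](OC(=O)/C(C)=C\C)/C(C)=C(\CCO)C(O)C(O)CC | intermediate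
21 | (5S,6E)-2,6-dimethyl-8,9-dioxo-7-(2-oxoethyl)undeca-2,6-dien-5-yl (Z)-2-methylbut-2-enoate | CC(C)=CC[C@H](OC(=O)/C(C)=C\C)/C(C)=C(\CC=O)C(=O)C(=O)CC | intermediate
22 | ketol, (2E,3S)-2-[(5R)-5-hydroxy-4-methyl-2,3-dioxocyclohexylidene]-6-methylhept-5-en-3-yl (Z)-2-methylbut-2-enoate, C4 epimers (not isolated) | CC(C)=CC[C@H](OC(=O)/C(C)=C\C)/C(C)=C1\C[C@@H](O)C(C)C(=O)C1=O | intermediate
23 | diosphenol, (2E,3S)-2-[(5R)-3,5-dihydroxy-4-methyl-2-oxocyclohex-3-en-1-ylidene]-6-methylhept-5-en-3-yl (Z)-2-methylbut-2-enoate | CC(C)=CC[C@H](OC(=O)/C(C)=C\C)/C(C)=C1\C[C@@H](O)C(C)=C(O)C1=O | intermediate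
24 | (2E,3S)-2-[(5R)-3-acetoxy-5-hydroxy-4-methyl-2-oxocyclohex-3-en-1-ylidene]-6-methylhept-5-en-3-yl (Z)-2-methylbut-2-enoate | CC(C)=CC[C@H](OC(=O)/C(C)=C\C)/C(C)=C1\C[C@@H](O)C(C)=C(OC(C)=O)C1=O | target

Total step count: 14. Longest linear sequence: 13 steps (steps 1–3 and 5–14; step 4 prepares the second fragment).

Steps most likely to fail

1. Step 13. Facial selectivity at the aldehyde may be poor or reversed, because the catalyst is the only controlling element and the secondary enamine of an ethyl ketone is crowded. Uncatalysed cyclisation may also start before the catalyst engages, and the aldehyde may be drawn into dienamine formation. Fallback, from 21 back to 23: 21 is cyclised without stereocontrol (Et3N, 0.2 equiv, CH2Cl2, 0 °C), which should give 23 together with the C5 epimer of diosphenol 23 F1. The two are diastereomers and are separated by chromatography. F1 is then inverted by a Mitsunobu reaction (4-nitrobenzoic acid, PPh3, DIAD, THF, 0 °C) to the (5R)-4-nitrobenzoate of diosphenol 23 F2. Selective methanolysis of this activated ester (K2CO3, MeOH, 0 °C) should return 23, the hindered angelate being much slower to cleave.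

2. Step 7. Carbometalation may be slow at an alkynol that is branched on both sides, the alkenylmagnesium intermediate may lose silanolate to give an allene, and iodinolysis may be incomplete. Fallback, from 5 back to 13: the carbometalation is moved to an unhindered primary alkynol, and the carbinol centre is built afterwards.
 - Alkyne 5 is hydroxymethylated (n-BuLi, then paraformaldehyde, THF) to 4,5-bis[(tert-butyldimethylsilyl)oxy]hept-2-yn-1-ol F3.
 - The same directed anti-carbomagnesiation and iodinolysis (MeMgBr, CuI, THF; then I2) should give (2Z)-4,5-bis[(tert-butyldimethylsilyl)oxy]-3-iodo-2-methylhept-2-en-1-ol F4.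
 - Oxidation with MnO2 (CH2Cl2) gives (2Z)-4,5-bis[(tert-butyldimethylsilyl)oxy]-3-iodo-2-methylhept-2-enal F5.
 - Brown allylation, with the Ipc2B(allyl) enantiomer that delivers the (S)-carbinol, gives (4S,5Z)-7,8-bis[(tert-butyldimethylsilyl)oxy]-6-iodo-5-methyldeca-1,5-dien-4-ol F6.
 - Cross-metathesis with 2-methylbut-2-ene (Grubbs second-generation catalyst) turns the allyl into the prenyl group and returns 13; steps 4–6 are then not needed.

3. Step 14. Site selectivity between the enol and the C5 hydroxyl may be lost, or base may transfer the acetyl group from the enol ester to the neighbouring C5 hydroxyl, so that over-acetylation or the wrong acetate results. Fallback, from 23 back to 24: both hydroxyls are silylated (TESCl, imidazole, DMF) to the bis(triethylsilyl) ether of diosphenol 23 F7. The enol silyl ether alone is cleaved (K2CO3, MeOH, 0 °C) to the C5 triethylsilyl ether of diosphenol 23 F8. Acetylation (Ac2O, Et3N, DMAP, CH2Cl2) gives the C5 triethylsilyl ether of target 24 F9, and HF·pyridine (THF, 0 °C) removes the silyl group under acidic conditions in which the enol acetate does not migrate, giving 24.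

Further compounds
F1 | step 13 | (2E,3S)-2-[(5S)-3,5-dihydroxy-4-methyl-2-oxocyclohex-3-en-1-ylidene]-6-methylhept-5-en-3-yl (Z)-2-methylbut-2-enoate | CC(C)=CC[C@H](OC(=O)/C(C)=C\C)/C(C)=C1\C[C@H](O)C(C)=C(O)C1=O
F2 | step 13 | (2E,3S)-2-[(5R)-3-hydroxy-4-methyl-5-(4-nitrobenzoyloxy)-2-oxocyclohex-3-en-1-ylidene]-6-methylhept-5-en-3-yl (Z)-2-methylbut-2-enoate | CC(C)=CC[C@H](OC(=O)/C(C)=C\C)/C(C)=C1\C[C@@H](OC(=O)c2ccc(cc2)[N+](=O)[O-])C(C)=C(O)C1=O
F3 | step 7 | 4,5-bis[(tert-butyldimethylsilyl)oxy]hept-2-yn-1-ol | CCC(O[Si](C)(C)C(C)(C)C)C(O[Si](C)(C)C(C)(C)C)C#CCO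
F4 | step 7 | (2Z)-4,5-bis[(tert-butyldimethylsilyl)oxy]-3-iodo-2-methylhept-2-en-1-ol | OC/C(C)=C(\I)C(O[Si](C)(C)C(C)(C)C)C(O[Si](C)(C)C(C)(C)C)CC
F5 | step 7 | (2Z)-4,5-bis[(tert-butyldimethylsilyl)oxy]-3-iodo-2-methylhept-2-enal | O=C/C(C)=C(\I)C(O[Si](C)(C)C(C)(C)C)C(O[Si](C)(C)C(C)(C)C)CC
F6 | step 7 | (4S,5Z)-7,8-bis[(tert-butyldimethylsilyl)oxy]-6-iodo-5-methyldeca-1,5-dien-4-ol | C=CC[C@H](O)/C(C)=C(\I)C(O[Si](C)(C)C(C)(C)C)C(O[Si](C)(C)C(C)(C)C)CC
F7 | step 14 | (2E,3S)-2-[(5R)-4-methyl-2-oxo-3,5-bis(triethylsilyloxy)cyclohex-3-en-1-ylidene]-6-methylhept-5-en-3-yl (Z)-2-methylbut-2-enoate | CC(C)=CC[C@H](OC(=O)/C(C)=C\C)/C(C)=C1\C[C@@H](O[Si](CC)(CC)CC)C(C)=C(O[Si](CC)(CC)CC)C1=O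
F8 | step 14 | (2E,3S)-2-[(5R)-3-hydroxy-4-methyl-2-oxo-5-(triethylsilyloxy)cyclohex-3-en-1-ylidene]-6-methylhept-5-en-3-yl (Z)-2-methylbut-2-enoate | CC(C)=CC[C@H](OC(=O)/C(C)=C\C)/C(C)=C1\C[C@@H](O[Si](CC)(CC)CC)C(C)=C(O)C1=O
F9 | step 14 | (2E,3S)-2-[(5R)-3-acetoxy-4-methyl-2-oxo-5-(triethylsilyloxy)cyclohex-3-en-1-ylidene]-6-methylhept-5-en-3-yl (Z)-2-methylbut-2-enoate | CC(C)=CC[C@H](OC(=O)/C(C)=C\C)/C(C)=C1\C[C@@H](O[Si](CC)(CC)CC)C(C)=C(OC(C)=O)C1=O
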